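**Strategy.** The ten-membered ring is disconnected at C2–C3, the only ring bond that joins two unfunctionalised allylic methylenes and the one farthest from the crowded C6–C9 oxygen tetrad. An open chain that already carries both trisubstituted olefins with fixed geometry (C1=C10 Z, C4=C5 E), a C3 phenylsulfonyl group and a C2 allylic bromide is closed in one operation by intramolecular alkylation of the sulfonyl carbanion. The precursor comes from L-arabinose (C5–C9, with C11–C13 added at C7) and but-2-yn-1-ol (C1, C2, C10, C14). O6 and O9 are silyl ethers, O7/O8 an acetonide, and the lactone is masked as a C12 PMB ether.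

Key step: step 18

Remark: germacranolide numbering of the target (C1–C15, oxygens named after their carbons) is used for all intermediates; 2 and 15 are anomer mixtures and 27/28 are mixtures at C3, which is of no consequence.

Step 1
Reactants: 1 L-arabinose
Product: 2 5-O-(tert-butyldiphenylsilyl)-L-arabinofuranose
Conditions: TBDPSCl, imidazole, DMF, 0 °C → rt
Reagents that add atoms: tert-butyl(chloro)diphenylsilane, CC(C)(C)[Si](Cl)(c1ccccc1)c1ccccc1
Why: The bulky silyl chloride should react only at the primary 5-OH and thereby lock the sugar in its furanose form (selective O-silylation), with no stereocentre touched.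

Step 2
Reactants: 2 5-O-TBDPS-L-arabinofuranose
Product: 3 5-O-TBDPS-1,2-O-isopropylidene-β-L-arabinofuranose
Conditions: Me2C(OMe)2, p-TsOH·H2O (cat.), acetone, rt
Reagents that add atoms: 2,2-dimethoxypropane, COC(C)(C)OC
Why: Acid-catalysed acetonide formation can engage only the cis O1/O2 pair of the β-furanose, which leaves 3-OH as the single free hydroxyl.

Step 3
Reactants: 3 1,2-acetonide alcohol
Product: 4 5-O-TBDPS-1,2-O-isopropylidene-β-L-threo-pentofuranos-3-ulose
Conditions: Dess–Martin periodinane, CH2Cl2, rt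
Reagents that add atoms: none
Why: Dess–Martin oxidation of the lone secondary alcohol needs no base, so the flanking stereocentres (later C8 and C6) should not epimerise.

Step 4
Reactants: 5 2,3-dibromopropene
Product: 6 2-bromoallyl 4-methoxybenzyl ether
Conditions: 4-MeOC6H4CH2OH, NaH, THF, 0 °C; then 5, 0 °C → rt
Reagents that add atoms: 4-methoxybenzyl alcohol, COc1ccc(CO)cc1
Why: Williamson etherification, in which the alkoxide displaces the allylic bromide by SN2 while the vinylic bromide is inert.

Step 5
Reactants: 4 3-ulose; 6 2-bromoallyl PMB ether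
Product: 8 C7-branched 1,2-O-isopropylidene-β-L-lyxofuranose (tertiary alcohol), via 2-lithioallyl PMB ether 7 (not isolated)
Conditions: 6, t-BuLi (2 equiv), Et2O, −78 °C; then 4, THF, −78 °C; H2O
Reagents that add atoms: none
Why: Bromine–lithium exchange gives the vinyllithium, whose 1,2-addition to the ketone should occur on the convex face anti to the cis-fused acetonide and the C4 side chain, which sets the tertiary carbinol (C7) with O7 cis to O8 and brings in C11–C13 with O12 as a PMB ether that survives the fluoride of step 6.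

Step 6
Reactants: 8 branched silyl ether
Product: 9 branched furanose with free primary 5-OH
Conditions: Bu4NF, THF, 0 °C → rt
Reagents that add atoms: none
Why: Fluoride-mediated desilylation removes the only silyl group present, and the PMB ether, acetonide and tertiary alcohol are inert.

Step 7
Reactants: 9 primary alcohol; 10 ethyl 2-(triphenylphosphoranylidene)propanoate
Product: 12 ethyl (E)-enoate (C3–C5 arm), via C5 aldehyde 11 (not isolated)
Conditions: Dess–Martin periodinane, CH2Cl2, 0 °C → rt; then 10 (excess), rt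
Reagents that add atoms: none
Why: One-pot oxidation/Wittig olefination avoids isolating the epimerisable α-alkoxy aldehyde, and the stabilised α-methyl ylide should give the E-trisubstituted enoate that fixes the C4=C5 geometry and adds C3, C4 and C15.

Step 8
Reactants: 12 enoate
Product: 13 (E)-allylic alcohol (C3–OH)
Conditions: i-Bu2AlH, CH2Cl2, −78 °C
Reagents that add atoms: none
Why: 1,2-Reduction of the conjugated ester by the aluminium hydride at low temperature gives the allylic alcohol without touching the acetonide or the olefin geometry.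

Step 9
Reactants: 13 allylic alcohol
Product: 14 (E)-allyl phenyl sulfide
Conditions: PhSSPh, n-Bu3P, THF, 0 °C → rt
Reagents that add atoms: diphenyl disulfide, c1ccc(SSc2ccccc2)cc1
Why: Disulfide–phosphine thioetherification (Hata reaction) converts only the primary allylic alcohol by SN2 at carbon, and sulfur is carried as the sulfide because the acidic α-protons of a sulfone would not survive the Grignard addition of step 13.

Step 10
Reactants: 14 1,2-acetonide
Product: 15 2,3-O-isopropylidene lactol (O7/O8 acetonide, C9 hemiacetal)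
Conditions: p-TsOH·H2O (cat.), acetone, rt
Reagents that add atoms: none
Why: Acid-catalysed acetal migration should move the isopropylidene group to the cis O2/O3 pair, the arrangement preferred by lyxofuranoses, which protects O7/O8 and frees the C9 lactol.

Step 11
Reactants: 16 but-2-yn-1-ol
Product: 18 (Z)-3-iodobut-2-en-1-ol, via sodium alkenylalanate 17 (not isolated)
Conditions: NaAlH2(OCH2CH2OCH3)2, THF, 0 °C → rt; then I2, −78 → 0 °C
Reagents that add atoms: iodine, II
Why: Alkoxide-directed trans-hydroalumination of the propargylic alcohol followed by iodinolysis of the carbon–aluminium bond with retention gives the Z-iodide that fixes the C1=C10 geometry.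

Step 12
Reactants: 18 iodo alcohol
Product: 19 (Z)-3-iodobut-2-enyl tert-butyldimethylsilyl ether
Conditions: TBSCl, imidazole, CH2Cl2, 0 °C → rt
Reagents that add atoms: tert-butyl(chloro)dimethylsilane, CC(C)(C)[Si](C)(C)Cl
Why: Standard silylation of a primary alcohol, which gives a group that can later be removed selectively next to secondary silyl ethers.

Step 13
Reactants: 15 lactol; 19 alkenyl iodide
Product: 22 open-chain C6/C9 diol, via alkenyllithium 20 (not isolated), via alkenylmagnesium bromide 21 (not isolated)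
Conditions: 19, t-BuLi (2 equiv), Et2O, −78 °C; MgBr2·OEt2, −78 → 0 °C; then 15, THF, −20 °C → rt (about 3 equiv of 21)
Reagents that add atoms: none
Why: Exchange and transmetalation retain the olefin geometry, and the Grignard reagent should add to the open hydroxy aldehyde through a magnesium chelate between the carbonyl and the α-oxygen O8 (Cram chelate model), opposite the quaternary C7, which sets C9 with O9 syn (threo) to O8, the sense usual for Grignard additions to 2,3-O-isopropylidene lactols of the manno/lyxo type.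

Step 14
Reactants: 22 diol
Product: 23 6,9-bis-TBS ether
Conditions: TBSOTf, 2,6-lutidine, CH2Cl2, −78 → 0 °C
Reagents that add atoms: tert-butyldimethylsilyl triflate, CC(C)(C)[Si](C)(C)OS(=O)(=O)C(F)(F)F
Why: The silyl triflate with a hindered base silylates both hindered secondary allylic alcohols, which are released together on lactol opening and therefore share one protecting group.

Step 15
Reactants: 23 sulfide
Product: 24 allylic phenyl sulfone
Conditions: H2O2 (30% aq.), (NH4)6Mo7O24·4H2O (cat.), EtOH, 0 °C
Reagents that add atoms: hydrogen peroxide, OO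
Why: Molybdate-catalysed peroxide oxidation is chemoselective for sulfur over the three olefins, and running it cold through the sulfoxide to the sulfone should limit Mislow–Evans equilibration of the allylic sulfoxide.

Step 16
Reactants: 24 tris-silyl ether
Product: 25 C2 allylic alcohol
Conditions: HF·pyridine, pyridine, THF, 0 °C
Reagents that add atoms: none
Why: Buffered HF·pyridine cleaves the unhindered primary allylic silyl ether much faster than the two hindered secondary ones (selective desilylation).

Step 17
Reactants: 25 allylic alcohol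
Product: 26 C2 allylic bromide (cyclisation precursor)
Conditions: CBr4, PPh3, CH2Cl2, −20 → 0 °C
Reagents that add atoms: carbon tetrabromide, BrC(Br)(Br)Br
Why: Appel bromination converts the primary allylic alcohol into the bromide by SN2 under neutral conditions, which keeps the Z geometry and leaves the acidic sulfone untouched.

Step 18
Reactants: 26 open-chain C3 sulfone C2 bromide
Product: 28 macrocyclic sulfone (ten-membered 1(10)Z,4E-diene; C3 epimers), via potassium sulfonyl carbanion 27 (not isolated)
Conditions: KN(SiMe3)2, THF, −78 °C, slow addition of 26 by syringe pump to about 1 mM; then −78 → −20 °C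
Reagents that add atoms: none
Why: The amide base deprotonates C3 to a sulfonyl-stabilised allyl anion (27) that displaces the primary allylic bromide at C2 by intramolecular SN2, forming C2–C3. The closest known reaction type is the macrocyclising alkylation of sulfur-stabilised allylic carbanions by allylic halides used for cyclodeca-1,5-dienes. The ten-membered ring closes in a 10-exo-tet mode. The only new stereocentre, C3, is formed without control and is erased in step 19, while both olefin geometries are already fixed in the chain. The step needs α- over γ-alkylation (the sulfone localises charge on C3 and C5 is shielded by C6/C7), SN2 over SN2′ (primary C2 against fully substituted C10) and cyclisation over oligomerisation (high dilution, with the acetonide and two trisubstituted olefins cutting down the free rotors). No other electrophile is present, since the lactone is masked as an ether and every hydroxyl is capped.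

Step 19
Reactants: 28 macrocyclic sulfone
Product: 29 desulfonylated (1(10)Z,4E)-macrocycle
Conditions: PdCl2(dppp) (cat.; dppp = Ph2P(CH2)3PPh2), LiBHEt3, THF, 0 °C
Reagents that add atoms: none
Why: Zerovalent palladium formed in situ ionises the allylic sulfone to a π-allyl complex and hydride should be delivered to the less hindered C3 terminus (palladium-catalysed reductive desulfonylation), which removes the temporary stereocentre and keeps the C4=C5 E olefin in place.

Step 20
Reactants: 29 PMB ether
Product: 30 C12 primary allylic alcohol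
Conditions: DDQ, CH2Cl2/pH 7 buffer, 0 °C
Reagents that add atoms: none
Why: Oxidative cleavage of the electron-rich PMB ether by DDQ in wet dichloromethane leaves silyl ethers, acetonide and the isolated olefins alone.

Step 21
Reactants: 30 bis-silyl ether
Product: 31 6,9,12-triol
Conditions: Bu4NF, THF, rt → 45 °C
Reagents that add atoms: none
Why: Fluoride cleaves both secondary silyl ethers at a stage where no base-sensitive methylene lactone is yet present.

Step 22
Reactants: 31 triol
Product: 34 α-methylene γ-lactone alcohol (6,12-olide; free 9-OH), via hydroxy enal 32 (not isolated), via lactol 33 (not isolated)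
Conditions: TEMPO (cat.), PhI(OAc)2, CH2Cl2, rt
Reagents that add atoms: none
Why: The oxoammonium oxidant should take the primary allylic alcohol in preference to the two hindered secondary ones, the enal is trapped by O6 as the five-membered lactol (a lactol on O9 would be six-membered and trans-fused to the dioxolane) and this is oxidised on to the lactone (oxidative lactonisation).

Step 23
Reactants: 34 lactone alcohol; 35 angelic acid
Product: 37 9-O-angelate acetonide, via mixed anhydride 36 (not isolated)
Conditions: 35, 2,4,6-Cl3C6H2COCl, Et3N, toluene, rt; then 34, 70 °C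
Reagents that add atoms: none
Why: Yamaguchi esterification through the mixed anhydride without a nucleophilic catalyst acylates the free 9-OH and avoids the addition–elimination pathway that turns angelates into tiglates.

Step 24
Reactants: 37 angelate acetonide
Product: 38 target CNP0303917.1
Conditions: CF3CO2H/H2O (9:1), CH2Cl2, 0 °C
Reagents that add atoms: none
Why: Acid-catalysed ketal hydrolysis frees the 7,8-diol, and a short cold exposure should spare the angelate, the lactone and the 1(10),4-diene, whose olefins are deactivated towards protonation by the allylic oxygens at C6 and C9.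

**Compound list**

1 | L-arabinose | O=C[C@H](O)[C@@H](O)[C@@H](O)CO | starting material
2 | 5-O-(tert-butyldiphenylsilyl)-L-arabinofuranose (anomer mixture) | OC1O[C@@H](CO[Si](c2ccccc2)(c2ccccc2)C(C)(C)C)[C@H](O)[C@H]1O | intermediate
3 | 5-O-(tert-butyldiphenylsilyl)-1,2-O-isopropylidene-β-L-arabinofuranose | CC1(C)O[C@H]2O[C@@H](CO[Si](c3ccccc3)(c3ccccc3)C(C)(C)C)[C@H](O)[C@H]2O1 | intermediate
4 | 5-O-(tert-butyldiphenylsilyl)-1,2-O-isopropylidene-β-L-threo-pentofuranos-3-ulose | CC1(C)O[C@H]2O[C@@H](CO[Si](c3ccccc3)(c3ccccc3)C(C)(C)C)C(=O)[C@H]2O1 | intermediate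
5 | 2,3-dibromopropene | C=C(Br)CBr | starting material
6 | 1-[(2-bromoprop-2-en-1-yl)oxymethyl]-4-methoxybenzene (2-bromoallyl PMB ether) | C=C(Br)COCc1ccc(OC)cc1 | intermediate
7 | [3-(4-methoxybenzyloxy)prop-1-en-2-yl]lithium | [Li]C(=C)COCc1ccc(OC)cc1 | intermediate
8 | 5-O-(tert-butyldiphenylsilyl)-1,2-O-isopropylidene-3-C-[3-(4-methoxybenzyloxy)prop-1-en-2-yl]-β-L-lyxofuranose (tertiary 3-OH cis to the acetonide) | CC1(C)O[C@H]2O[C@@H](CO[Si](c3ccccc3)(c3ccccc3)C(C)(C)C)[C@](O)(C(=C)COCc3ccc(OC)cc3)[C@H]2O1 | intermediate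
9 | 1,2-O-isopropylidene-3-C-[3-(4-methoxybenzyloxy)prop-1-en-2-yl]-β-L-lyxofuranose | CC1(C)O[C@H]2O[C@@H](CO)[C@](O)(C(=C)COCc3ccc(OC)cc3)[C@H]2O1 | intermediate
10 | ethyl 2-(triphenylphosphoranylidene)propanoate | CCOC(=O)C(C)=P(c1ccccc1)(c1ccccc1)c1ccccc1 | starting material
11 | 1,2-O-isopropylidene-3-C-[3-(4-methoxybenzyloxy)prop-1-en-2-yl]-β-L-lyxo-pentodialdo-1,4-furanose (C5 aldehyde) | CC1(C)O[C@H]2O[C@@H](C=O)[C@](O)(C(=C)COCc3ccc(OC)cc3)[C@H]2O1 | intermediate
12 | ethyl (E)-2-methylprop-2-enoate carrying at its 3-position the furanos-4-yl unit of 9 (arm (E)-CH=C(CH3)CO2Et on the ring carbon that becomes C6) | CC1(C)O[C@H]2O[C@@H](/C=C(\C)C(=O)OCC)[C@](O)(C(=C)COCc3ccc(OC)cc3)[C@H]2O1 | intermediate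
13 | the corresponding (E)-allylic alcohol, arm (E)-CH=C(CH3)CH2OH | CC1(C)O[C@H]2O[C@@H](/C=C(\C)CO)[C@](O)(C(=C)COCc3ccc(OC)cc3)[C@H]2O1 | intermediate
14 | the corresponding (E)-allyl phenyl sulfide, arm (E)-CH=C(CH3)CH2SPh | CC1(C)O[C@H]2O[C@@H](/C=C(\C)CSc3ccccc3)[C@](O)(C(=C)COCc3ccc(OC)cc3)[C@H]2O1 | intermediate
15 | L-lyxo-configured 2,3-O-isopropylidene furanose lactol with the (E)-2-methyl-3-(phenylthio)prop-1-enyl arm on the ring carbon that becomes C6 and the 3-(4-methoxybenzyloxy)prop-1-en-2-yl group on the one that becomes C7 (anomer mixture) | OC1O[C@@H](/C=C(\C)CSc2ccccc2)[C@@]2(C(=C)COCc3ccc(OC)cc3)OC(C)(C)O[C@@H]12 | intermediate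
16 | but-2-yn-1-ol | CC#CCO | starting material
17 | sodium 2,2-bis(2-methoxyethoxy)-3-methyl-2,5-dihydro-1,2-oxaluminol-2-uide (cyclic alkenylalanate) | [Na+].CC1=CCO[Al-]1(OCCOC)OCCOC | intermediate
18 | (Z)-3-iodobut-2-en-1-ol | C/C(I)=C/CO | intermediate
19 | (Z)-tert-butyl[(3-iodobut-2-en-1-yl)oxy]dimethylsilane | C/C(I)=C/CO[Si](C)(C)C(C)(C)C | intermediate
20 | [4-(tert-butyldimethylsilyloxy)but-2-en-2-yl]lithium, lithium cis to the silyloxymethyl group | [Li]/C(C)=C\CO[Si](C)(C)C(C)(C)C | intermediate
21 | [4-(tert-butyldimethylsilyloxy)but-2-en-2-yl]magnesium bromide, magnesium cis to the silyloxymethyl group | Br[Mg]/C(C)=C\CO[Si](C)(C)C(C)(C)C | intermediate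
22 | open-chain (1(10)Z,4E) C6,C9-diol: C2 OTBS, C3 SPh, O7/O8 acetonide, C12 OPMB, configuration at C6–C9 as in the target | CC(C)(C)[Si](C)(C)OC/C=C(/C)[C@@H](O)[C@@H]1OC(C)(C)O[C@]1(C(=C)COCc2ccc(OC)cc2)[C@@H](O)/C=C(\C)CSc3ccccc3 | intermediate
23 | 6,9-bis-O-TBS ether of 22 | CC(C)(C)[Si](C)(C)OC/C=C(/C)[C@@H](O[Si](C)(C)C(C)(C)C)[C@@H]1OC(C)(C)O[C@]1(C(=C)COCc2ccc(OC)cc2)[C@@H](O[Si](C)(C)C(C)(C)C)/C=C(\C)CSc3ccccc3 | intermediate
24 | the corresponding C3 phenyl sulfone | CC(C)(C)[Si](C)(C)OC/C=C(/C)[C@@H](O[Si](C)(C)C(C)(C)C)[C@@H]1OC(C)(C)O[C@]1(C(=C)COCc2ccc(OC)cc2)[C@@H](O[Si](C)(C)C(C)(C)C)/C=C(\C)CS(=O)(=O)c3ccccc3 | intermediate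
25 | C2 allylic alcohol of the sulfone | OC/C=C(/C)[C@@H](O[Si](C)(C)C(C)(C)C)[C@@H]1OC(C)(C)O[C@]1(C(=C)COCc2ccc(OC)cc2)[C@@H](O[Si](C)(C)C(C)(C)C)/C=C(\C)CS(=O)(=O)c3ccccc3 | intermediate
26 | open-chain C3 phenylsulfonyl C2 bromide (O6/O9 TBS, O7/O8 acetonide, C12 OPMB, 1(10)Z,4E) | BrC/C=C(/C)[C@@H](O[Si](C)(C)C(C)(C)C)[C@@H]1OC(C)(C)O[C@]1(C(=C)COCc2ccc(OC)cc2)[C@@H](O[Si](C)(C)C(C)(C)C)/C=C(\C)CS(=O)(=O)c3ccccc3 | intermediate
27 | potassium salt of the C3 carbanion of 26 | [K+].BrC/C=C(/C)[C@@H](O[Si](C)(C)C(C)(C)C)[C@@H]1OC(C)(C)O[C@]1(C(=C)COCc2ccc(OC)cc2)[C@@H](O[Si](C)(C)C(C)(C)C)/C=C(\C)[CH-]S(=O)(=O)c3ccccc3 | intermediate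
28 | ten-membered (1(10)Z,4E)-diene with C3 phenylsulfonyl group (both C3 epimers), O6/O9 TBS, O7/O8 acetonide, C11 as 3-(4-methoxybenzyloxy)prop-1-en-2-yl | C1/C=C(/C)[C@@H](O[Si](C)(C)C(C)(C)C)[C@@H]2OC(C)(C)O[C@]2(C(=C)COCc3ccc(OC)cc3)[C@@H](O[Si](C)(C)C(C)(C)C)/C=C(\C)C1S(=O)(=O)c4ccccc4 | intermediate
29 | desulfonylated macrocycle | C1/C=C(/C)[C@@H](O[Si](C)(C)C(C)(C)C)[C@@H]2OC(C)(C)O[C@]2(C(=C)COCc3ccc(OC)cc3)[C@@H](O[Si](C)(C)C(C)(C)C)/C=C(\C)C1 | intermediate
30 | macrocyclic C12 alcohol (O6/O9 TBS) | C1/C=C(/C)[C@@H](O[Si](C)(C)C(C)(C)C)[C@@H]2OC(C)(C)O[C@]2(C(=C)CO)[C@@H](O[Si](C)(C)C(C)(C)C)/C=C(\C)C1 | intermediate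
31 | macrocyclic 6,9,12-triol 7,8-acetonide | C1/C=C(/C)[C@@H](O)[C@@H]2OC(C)(C)O[C@]2(C(=C)CO)[C@@H](O)/C=C(\C)C1 | intermediate
32 | 6,9-dihydroxy C12 enal | C1/C=C(/C)[C@@H](O)[C@@H]2OC(C)(C)O[C@]2(C(=C)C=O)[C@@H](O)/C=C(\C)C1 | intermediate
33 | 6,12-lactol (C12 epimers) | C=C1C(O)O[C@H]2/C=C(\C)CC/C=C(/C)[C@@H](O)[C@@H]3OC(C)(C)O[C@]123 | intermediate
34 | (1(10)Z,4E)-9-hydroxy-7,8-O-isopropylidene-germacra-1(10),4,11(13)-trien-12,6-olide | C=C1C(=O)O[C@H]2/C=C(\C)CC/C=C(/C)[C@@H](O)[C@@H]3OC(C)(C)O[C@]123 | intermediate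
35 | angelic acid, (Z)-2-methylbut-2-enoic acid | C/C=C(/C)C(=O)O | starting material
36 | (Z)-2-methylbut-2-enoic 2,4,6-trichlorobenzoic anhydride | C/C=C(/C)C(=O)OC(=O)c1c(Cl)cc(Cl)cc1Cl | intermediate
37 | 9-O-angeloyl-7,8-O-isopropylidene lactone | C=C1C(=O)O[C@H]2/C=C(\C)CC/C=C(/C)[C@@H](OC(=O)/C(C)=C\C)[C@@H]3OC(C)(C)O[C@]123 | intermediate
38 | CNP0303917.1, (1(10)Z,4E,6S,7S,8S,9R)-9-angeloyloxy-7,8-dihydroxygermacra-1(10),4,11(13)-trien-12,6-olide | C=C1C(=O)O[C@H]2/C=C(\C)CC/C=C(/C)[C@@H](OC(=O)/C(C)=C\C)[C@H](O)[C@@]12O | target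

**Step count.** Total: 24 steps. Longest linear sequence: 21 steps (L-arabinose to 38 through steps 1–3, 5–10 and 13–24; steps 4, 11 and 12 prepare the two side fragments).

**Steps most likely to fail**

Step 18 (ring closure). Intermolecular alkylation may outrun the strained ten-membered closure, or the base may consume the Z-allylic bromide before the ring forms. The fallback closes the same C2–C3 bond with the more nucleophilic sulfide-stabilised allyl anion and a less base-sensitive allylic chloride. It sets out from sulfide 23. HF·pyridine/pyridine in THF at 0 °C should cleave the primary silyl ether to give allylic alcohol F1. MsCl, LiCl and 2,4,6-collidine in DMF at 0 °C should give allylic chloride F2. n-BuLi/DABCO in THF at −78 °C under high dilution should deprotonate next to sulfur and close the ring to macrocyclic allyl phenyl sulfide F3. Oxidation of F3 with H2O2/(NH4)6Mo7O24·4H2O in EtOH at 0 °C rejoins the route at sulfone 28.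

Step 13 (C9 configuration). Chelation may not dominate, and attack on the opposite carbonyl face would erode the configuration at C9. The fallback sets C9 by hydride delivery instead of carbon delivery. From lactol 15, Ag2CO3 on Celite in toluene at reflux (Fétizon oxidation, which leaves the sulfide alone) should give lactone F4. Addition of alkenyllithium 20 in THF at −78 °C should stop at hemiketal F5. Reduction of its open hydroxy enone form with LiBH(s-Bu)3 and ZnCl2 in THF/CH2Cl2 at −78 °C should deliver hydride anti to the C8–O bond (Felkin–Anh) and give diol 22, where the route is rejoined.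

Step 19 (desulfonylation). Hydride may be delivered to C5, which would move the olefin to C3=C4, or the π-allyl intermediate may scramble the C4=C5 geometry. The fallback replaces the π-allyl/hydride pathway by single-electron reduction. Sodium amalgam (Na(Hg)) with Na2HPO4 in MeOH/THF at −20 °C on 28 should expel sulfinate from the radical anion, and the allyl anion should be protonated at the less hindered C3 to give 29 directly. No new compound is made (F0).

**Further compounds**

F1 | step 18 | C2 allylic alcohol of bis-TBS sulfide 23 | OC/C=C(/C)[C@@H](O[Si](C)(C)C(C)(C)C)[C@@H]1OC(C)(C)O[C@]1(C(=C)COCc2ccc(OC)cc2)[C@@H](O[Si](C)(C)C(C)(C)C)/C=C(\C)CSc3ccccc3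
F2 | step 18 | corresponding C2 allylic chloride | ClC/C=C(/C)[C@@H](O[Si](C)(C)C(C)(C)C)[C@@H]1OC(C)(C)O[C@]1(C(=C)COCc2ccc(OC)cc2)[C@@H](O[Si](C)(C)C(C)(C)C)/C=C(\C)CSc3ccccc3
F3 | step 18 | ten-membered (1(10)Z,4E)-diene with C3 phenylthio group (C3 epimers) | C1/C=C(/C)[C@@H](O[Si](C)(C)C(C)(C)C)[C@@H]2OC(C)(C)O[C@]2(C(=C)COCc3ccc(OC)cc3)[C@@H](O[Si](C)(C)C(C)(C)C)/C=C(\C)C1Sc4ccccc4
F4 | step 13 | 2,3-O-isopropylidene-L-lyxono-1,4-lactone corresponding to lactol 15 | O=C1O[C@@H](/C=C(\C)CSc2ccccc2)[C@@]2(C(=C)COCc3ccc(OC)cc3)OC(C)(C)O[C@@H]12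
F5 | step 13 | hemiketal from addition of 20 to F4 (C9 epimers) | OC1(/C(C)=C\CO[Si](C)(C)C(C)(C)C)O[C@@H](/C=C(\C)CSc2ccccc2)[C@@]2(C(=C)COCc3ccc(OC)cc3)OC(C)(C)O[C@@H]12
F0 | step 19 | none | none
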